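The numbers in the tables come from a simulation on assumed constants, and the scatter is random.

If I want to say how far a flask has gone, I work with the fraction of substrate left and take minus its logarithm, the log left, which is the vertical axis of a first-order plot.

| flask | substrate | coupling partner | free catalyst | time |
|---|---|---|---|---|
| green | 0.800 M | 1.60 M | 0.00160 M |  |
| teal | 0.320 M | 1.12 M | 0.00160 M |  |
| violet | 0.800 M | 1.60 M | 0.00240 M |  |
| red | 0.800 M | 0.800 M | 0.00160 M |  |
| ochre | 0.800 M | 1.60 M | 0.00390 M | 44 h |

- green run (time / h: [target] / M): 1.8: 0.032; 3.9: 0.096; 8.8: 0.168; 20: 0.303; 44: 0.442
- teal run (time / h: [target] / M): 1.8: 0.014; 3.9: 0.054; 8.8: 0.089; 20: 0.165; 44: 0.199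
- violet run (time / h: [target] / M): 1.8: 0.064; 3.9: 0.142; 8.8: 0.247; 20: 0.422; 44: 0.574
- red run (time / h: [target] / M): 1.8: 0.066; 3.9: 0.151; 8.8: 0.283; 20: 0.485; 44: 0.662

(scatter of a reading: 0.008 M)

- Overall: substrate + coupling partner -> target, with free catalyst as catalyst.
- Constant volume, constant temperature.
- The analysis sees a species whether free or bound.
- "The second partner" is coupling partner.
- An order is taken over about fifteen percent of the charge, up and down.

- apparent order in [substrate] of the starting rate, round the charge of the green run (the rate where two percent of its substrate have turned into target) (one fixed amount of target, the same in the runs compared)
- apparent order in [coupling partner] of the starting rate, round the charge of the green run (the rate where two percent of its substrate have turned into target)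
- target in the ochre run at 44 h, as a share of the substrate charged

I start with the coupling partner. Red and green differ in partner charge, so the ratio of their logs left gives an order of −0.710 at 3.9 h and −0.889 at 8.8 h. These two differ, but the scatter on green's earlier reading alone moves that order by 0.120, so I commit to their mean, −0.800.

If the substrate order is one, the log left at a given time, with partner and catalyst held, doesn't depend on the substrate charge; teal has green's catalyst charge, so I set teal's partner charge against green's first. At 8.8 h, teal's log left is 1.38 times green's, and the partner order predicts 1.33. The remainder gives an order of 0.958. I doubt the second digit, since teal's reading carries 8.99% scatter, so I say one.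

For ochre I need the log left at 44 h per green dose, 0.843 in violet: the log left divided by the catalyst charge as a multiple of green's. Green gives 0.804. If violet's figure held for ochre, ochre would reach 87.2%.

But the figure isn't constant in these readings: violet's stands above green's by 0.0390, though the scatter of one reading moves violet's figure by 0.0236. Taking that gap as real, I read the log left as a power of the catalyst charge from these two runs, with exponent 1.12. Carried from violet to ochre, this gives a log left of 2.17, so I commit to 88.6%.

The forecast gives 0.9, −0.8 and 84%, on these grounds: “Extrapolating violet's late rate (~0.004 M/h, falling) adds about 0.09–0.11 M, giving ≈0.67 M, or about 84%.”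

The flask gives 1.0, −0.81 and 89.4%. For ochre the forecast stands 5.4 percentage points low and my figure 0.80 points low.

    free catalyst + substrate ⇌ catalyst-substrate complex (712.8 /M/h, 1386 /h)
    catalyst-substrate complex + coupling partner → target + free catalyst (3960 /M/h)
    free catalyst + coupling partner ⇌ idle catalyst-reagent complex, settled at all times (18.70 /M)
    free catalyst + coupling partner → spent catalyst + coupling partner (0.6444 /M/h)

The ochre run ends at 0.921 per green dose, above violet's figure, and the red run, with green's catalyst and half its partner, reads 1.76. At the start of the ochre run, the resting state was the idle catalyst-reagent complex, 29.9 of it per free catalyst, while substrate passed through the catalyst-substrate complex to target. Over the 44 h, free catalyst also went to spent catalyst, free catalyst and idle catalyst-reagent complex together having a life of 30.0 h at the start, and the coupling partner ended at 55.3% of its charge.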